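**Retrosynthetic overview**
1. 15 ⇒ (removal of four MOM groups) 14 ⇒ cut C2–C1′: achiral chromone 12 + arylboronic acid 13. A Rh-catalysed asymmetric 1,4-arylation joins them and sets C2, the only stereocentre.
2. Enabling feature: the vinylogous ester O1–C2(H)=C3–C4=O of the γ-pyrone ring C. C2 is an unsubstituted, prochiral β-carbon, and O1 is tied back in the ring, so aryl-metal addition ends in protonation at C3 and not in loss of the oxygen.
3. 8-Prenyl group ⇒ 5-O-prenyl ether 8 by a para-Claisen–Cope shift. C6 (OMOM) and C4a are blocked, and C8 is the only C–H of ring A.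
4. 8 ⇒ 5,6,7-trihydroxychromone 5 ⇒ trimethoxychromone 4 ⇒ acetophenone 2 ⇒ 3,4,5-trimethoxyphenol 1. The Me→MOM exchange is made while the molecule is achiral and free of alkene.
5. Ring order: ring A is bought (1), ring C is closed in step 2 (O1–C2 bond), ring B arrives intact in step 8.

Key step: step 8

Remark: the descriptor in the target SMILES corresponds to (2S) (O1 > C1′ > C3 > H), so the aryl group has to reach the Re face of C2 of the chromone.

**Step 1**
Reactants: 1 3,4,5-trimethoxyphenol
Product: 2 1-(6-hydroxy-2,3,4-trimethoxyphenyl)ethan-1-one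
Conditions: AcOH, BF3·OEt2, 85 °C; aq. work-up
Reagents that add atoms: acetic acid, CC(=O)O
Why: Friedel–Crafts (Fries-type) C-acylation of the very electron-rich phenol takes place at one of its two equivalent free positions ortho to OH, and the new acyl group deactivates the ring against a second acylation.

**Step 2**
Reactants: 2 1-(6-hydroxy-2,3,4-trimethoxyphenyl)ethan-1-one
Product: 4 5,6,7-trimethoxy-4H-chromen-4-one, via enaminone 3 (not isolated)
Conditions: DMF-DMA, toluene, 100 °C; evaporate; then conc. HCl, CH2Cl2, 40 °C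
Reagents that add atoms: N,N-dimethylformamide dimethyl acetal, COC(OC)N(C)C
Why: Condensation of the methyl ketone with the amide acetal gives the enaminone, and acid then triggers addition–elimination of the phenol oxygen at the β-carbon (6-endo-trig, loss of Me2NH), which is the standard enaminone chromone synthesis and closes ring C.

**Step 3**
Reactants: 4 5,6,7-trimethoxy-4H-chromen-4-one
Product: 5 5,6,7-trihydroxy-4H-chromen-4-one
Conditions: BBr3 (5 equiv), CH2Cl2, −78 °C → rt; then ice/H2O, Ar
Reagents that add atoms: none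
Why: Lewis-acid aryl methyl ether cleavage with BBr3 removes all three methyl groups (the chelated 5-OMe first) at a stage with no alkene and no stereocentre, and the acid-stable γ-pyrone should survive.

**Step 4**
Reactants: 5 5,6,7-trihydroxy-4H-chromen-4-one
Product: 6 5-hydroxy-6,7-bis(methoxymethoxy)-4H-chromen-4-one
Conditions: MOMCl (2.1 equiv), K2CO3, acetone, 0 °C → rt, Ar
Reagents that add atoms: chloromethyl methyl ether, COCCl
Why: Williamson-type MOM ether formation under weak base should touch only 6-OH and 7-OH, because 5-OH is held in the hydrogen bond to C4=O, a selectivity that is standard for 5-hydroxychromones and 5-hydroxyflavones.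

**Step 5**
Reactants: 6 5-hydroxy-6,7-bis(methoxymethoxy)-4H-chromen-4-one; 7 1-bromo-3-methylbut-2-ene (prenyl bromide)
Product: 8 6,7-bis(methoxymethoxy)-5-[(3-methylbut-2-en-1-yl)oxy]-4H-chromen-4-one
Conditions: K2CO3, DMF, 40 °C
Reagents that add atoms: none
Why: Williamson O-alkylation (SN2) of the remaining chelated phenol with the reactive allylic bromide in a polar aprotic solvent favours O- over C-alkylation, and the MOM acetals are stable to base.

**Step 6**
Reactants: 8 6,7-bis(methoxymethoxy)-5-[(3-methylbut-2-en-1-yl)oxy]-4H-chromen-4-one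
Product: 11 5-hydroxy-6,7-bis(methoxymethoxy)-8-(3-methylbut-2-en-1-yl)-4H-chromen-4-one, via ortho-dienone 9 (not isolated), via para-dienone 10 (not isolated)
Conditions: Eu(fod)3 (10 mol %), NaHCO3, PhCl, 85 °C
Reagents that add atoms: none
Why: In this Eu(III)-catalysed aromatic para-Claisen–Cope rearrangement, chelation by O4/O5 speeds the first [3,3] shift to C6, the OMOM group there forbids re-aromatisation, dienone 9 therefore passes the allyl group on by a Cope [3,3] shift to C8 (the only C–H of ring A), and 10 tautomerises, the double allyl inversion returning a linear prenyl group.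

**Step 7**
Reactants: 11 5-hydroxy-6,7-bis(methoxymethoxy)-8-(3-methylbut-2-en-1-yl)-4H-chromen-4-one
Product: 12 5,6,7-tris(methoxymethoxy)-8-(3-methylbut-2-en-1-yl)-4H-chromen-4-one
Conditions: NaH, MOMCl, DMF, 0 °C
Reagents that add atoms: chloromethyl methyl ether, COCCl
Why: Full deprotonation breaks the hydrogen-bond chelate and the small MOM electrophile caps the hindered phenoxide (Williamson-type ether formation), so that no O4/O5 chelating site is left to bind rhodium in step 8.

**Step 8**
Reactants: 12 5,6,7-tris(methoxymethoxy)-8-(3-methylbut-2-en-1-yl)-4H-chromen-4-one; 13 [4-(methoxymethoxy)phenyl]boronic acid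
Product: 14 (2S)-2-[4-(methoxymethoxy)phenyl]-5,6,7-tris(methoxymethoxy)-8-(3-methylbut-2-en-1-yl)-2,3-dihydro-4H-chromen-4-one
Conditions: 13 (2.5 equiv, in portions), [RhCl(C2H4)2]2 (2.5 mol %), (S)-MeO-F12-BIPHEP (5.5 mol %), aq. KOH (5 mol %, only to turn Rh–Cl into Rh–OH), toluene/H2O 10:1, 30–40 °C, Ar
Reagents that add atoms: none
Why: In the Hayashi–Miyaura mechanism Rh–OH transmetalates with 13 to an aryl-rhodium species, the C2=C3 bond of 12 binds, syn-carborhodation puts the aryl group on C2 and rhodium on C3, and water protonates the oxa-π-allyl rhodium enolate to release 14 and regenerate Rh–OH. The closest known reaction type is the asymmetric 1,4-addition of arylboronic acids to chromones under Rh/chiral bisphosphine or Rh/chiral diene catalysis, which gives 2-arylchroman-4-ones directly. No ring is closed: ring C is kept and only loses its pyrone conjugation, so that one operation joins the two halves, brings ring C to the flavanone oxidation level and creates the only stereocentre from a flat, achiral precursor. C2 is controlled by the catalyst alone, because the (S)-biaryl bisphosphine leaves open the quadrant in which the chromone binds through its C2 Re face, the same spatial mode that gives (S)-3-arylcyclohexanones from cyclohexenone and that corresponds to (2S) here (the ligand antipode is available should the sense prove reversed). The step needs 1,4- over 1,2-addition, enone over prenyl alkene, and protonation over ring opening at O1; these are secured by the polarised O1–C2=C3–C4=O unit against an unactivated trisubstituted alkene, by the flanking 5-OMOM group that shields C4=O and removes the O4/O5 chelate, by O1 being locked in the ring, and by a medium without free base at or below 40 °C in which retro-oxa-Michael racemisation of 14 should not occur.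

**Step 9**
Reactants: 14 (2S)-2-[4-(methoxymethoxy)phenyl]-5,6,7-tris(methoxymethoxy)-8-(3-methylbut-2-en-1-yl)-2,3-dihydro-4H-chromen-4-one
Product: 15 nirurinetin, (2S)-5,6,7-trihydroxy-2-(4-hydroxyphenyl)-8-(3-methylbut-2-en-1-yl)-2,3-dihydro-4H-chromen-4-one
Conditions: cat. aq. HCl (3 M), degassed MeOH, 35–40 °C, Ar
Reagents that add atoms: none
Why: Acid-catalysed transacetalisation of the four phenolic MOM acetals to methanol is a standard end-game for prenylated flavanones, the non-basic medium avoids retro-oxa-Michael racemisation at C2, the mild acid should leave the prenyl group alone, and exclusion of air protects the pyrogallol ring.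

**Compound list**
1 | 3,4,5-trimethoxyphenol | COc1cc(O)cc(OC)c1OC | starting material
2 | 1-(6-hydroxy-2,3,4-trimethoxyphenyl)ethan-1-one | CC(=O)c1c(O)cc(OC)c(OC)c1OC | intermediate
3 | (E)-3-(dimethylamino)-1-(6-hydroxy-2,3,4-trimethoxyphenyl)prop-2-en-1-one (enaminone) | CN(C)/C=C/C(=O)c1c(O)cc(OC)c(OC)c1OC | intermediate
4 | 5,6,7-trimethoxy-4H-chromen-4-one | COc1cc2occc(=O)c2c(OC)c1OC | intermediate
5 | 5,6,7-trihydroxy-4H-chromen-4-one | O=c1ccoc2cc(O)c(O)c(O)c12 | intermediate
6 | 5-hydroxy-6,7-bis(methoxymethoxy)-4H-chromen-4-one | COCOc1cc2occc(=O)c2c(O)c1OCOC | intermediate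
7 | 1-bromo-3-methylbut-2-ene (prenyl bromide) | CC(C)=CCBr | starting material
8 | 6,7-bis(methoxymethoxy)-5-[(3-methylbut-2-en-1-yl)oxy]-4H-chromen-4-one | CC(C)=CCOc1c(OCOC)c(OCOC)cc2occc(=O)c12 | intermediate
9 | 6,7-bis(methoxymethoxy)-6-(2-methylbut-3-en-2-yl)-4H-chromene-4,5(6H)-dione (ortho-dienone, racemic) | C=CC(C)(C)C1(OCOC)C(=O)C2=C(C=C1OCOC)OC=CC2=O | intermediate
10 | 6,7-bis(methoxymethoxy)-8-(3-methylbut-2-en-1-yl)-4H-chromene-4,5(8H)-dione (para-dienone, racemic) | CC(C)=CCC1C(OCOC)=C(OCOC)C(=O)C2=C1OC=CC2=O | intermediate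
11 | 5-hydroxy-6,7-bis(methoxymethoxy)-8-(3-methylbut-2-en-1-yl)-4H-chromen-4-one | CC(C)=CCc1c(OCOC)c(OCOC)c(O)c2c1occc2=O | intermediate
12 | 5,6,7-tris(methoxymethoxy)-8-(3-methylbut-2-en-1-yl)-4H-chromen-4-one | CC(C)=CCc1c(OCOC)c(OCOC)c(OCOC)c2c1occc2=O | intermediate
13 | [4-(methoxymethoxy)phenyl]boronic acid | COCOc1ccc(B(O)O)cc1 | starting material
14 | (2S)-2-[4-(methoxymethoxy)phenyl]-5,6,7-tris(methoxymethoxy)-8-(3-methylbut-2-en-1-yl)-2,3-dihydro-4H-chromen-4-one | CC(C)=CCc1c(OCOC)c(OCOC)c(OCOC)c2c1O[C@H](c1ccc(OCOC)cc1)CC2=O | intermediate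
15 | nirurinetin, (2S)-5,6,7-trihydroxy-2-(4-hydroxyphenyl)-8-(3-methylbut-2-en-1-yl)-2,3-dihydro-4H-chromen-4-one | CC(C)=CCc1c(O)c(O)c(O)c2c1O[C@H](c1ccc(O)cc1)CC2=O | target

**Totals**
Total step count: 9.
Longest linear sequence: 9 steps (1 → 15). Compounds 7 and 13 are bought and enter in steps 5 and 8.

**Steps most likely to fail**

(i) Step 8. Carborhodation of the electron-rich, fully substituted chromone may be slower than protodeboronation of 13. The crowded 5-OMOM/8-prenyl periphery may also erode facial discrimination.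
The fallback sets out from 12 and returns at 14. The same C2–aryl bond is made with a more reactive stoichiometric aryl donor without stereocontrol, and the stereocentre is then sorted by kinetic resolution.
- 1-Bromo-4-(methoxymethoxy)benzene and Mg in THF give 4-(methoxymethoxy)phenylmagnesium bromide F1.
- Its CuBr·SMe2-catalysed, Me3SiCl-accelerated 1,4-addition to 12 at −40 °C should give the racemic 4-(trimethylsilyloxy)-2H-chromene silyl enol ether F2.
- Dilute citric acid hydrolyses this to the racemic tetra-MOM flavanone F3.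
- Noyori–Ikariya transfer hydrogenation of the racemate with RuCl[(R,R)-TsDPEN](p-cymene) and HCO2H/Et3N is stopped near half conversion. It should reduce the (2R)-ketone to the cis-(2R,4R)-flavan-4-ol F4 and leave the (2S)-ketone, which after chromatography is 14.

(ii) Step 6. The allyl–O5 bond may ionise with loss of the prenyl group. The sequence may also stall, because the first [3,3] shift has to join two fully substituted carbons.
The fallback sets out from 6 and returns at 11. It replaces the pericyclic chemistry by halogenation and cross-coupling, so that steps 5 and 6 are not needed.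
- NIS in DMF at 0 °C should iodinate the only free ring-A position, para to 5-OH, to give 5-hydroxy-8-iodo-6,7-bis(methoxymethoxy)-4H-chromen-4-one F5.
- Stille coupling with tributyl(3-methylbut-2-en-1-yl)stannane (Pd(PPh3)4, DMF, 80 °C) should then give 11.

(iii) Step 9. Acid may induce addition of 7-OH to the protonated prenyl alkene, slow ionisation at C2 may cost enantiopurity, and the pyrogallol ring may oxidise during a long reaction.
The fallback sets out from 5 and returns at 15. Fluoride-labile silyl ethers replace all acetals, so that no acid is needed at the end.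
- TBSCl and imidazole in DMF should give 6,7-bis(tert-butyldimethylsilyloxy)-5-hydroxy-4H-chromen-4-one F6.
- Mitsunobu etherification with 3-methylbut-2-en-1-ol (PPh3, DIAD, THF) gives the 5-O-prenyl ether F7.
- The same Eu(fod)3-catalysed para-Claisen–Cope rearrangement gives the 8-prenyl-5-hydroxychromone F8.
- TBSOTf and 2,6-lutidine give the tris-silyl ether F9.
- The conditions of step 8 with commercial [4-(tert-butyldimethylsilyloxy)phenyl]boronic acid should give the (2S)-tetrasilyl flavanone F10.
- Et3N·3HF in THF at 0 °C releases 15.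

**Further compounds**
F1 | step 8 | 4-(methoxymethoxy)phenylmagnesium bromide | COCOc1ccc([Mg]Br)cc1
F2 | step 8 | rac-2-[4-(methoxymethoxy)phenyl]-5,6,7-tris(methoxymethoxy)-8-(3-methylbut-2-en-1-yl)-4-(trimethylsilyloxy)-2H-chromene | CC(C)=CCc1c(OCOC)c(OCOC)c(OCOC)c2c1OC(c1ccc(OCOC)cc1)C=C2O[Si](C)(C)C
F3 | step 8 | rac-2-[4-(methoxymethoxy)phenyl]-5,6,7-tris(methoxymethoxy)-8-(3-methylbut-2-en-1-yl)-2,3-dihydro-4H-chromen-4-one | CC(C)=CCc1c(OCOC)c(OCOC)c(OCOC)c2c1OC(c1ccc(OCOC)cc1)CC2=O
F4 | step 8 | (2R,4R)-2-[4-(methoxymethoxy)phenyl]-5,6,7-tris(methoxymethoxy)-8-(3-methylbut-2-en-1-yl)chroman-4-ol | CC(C)=CCc1c(OCOC)c(OCOC)c(OCOC)c2c1O[C@@H](c1ccc(OCOC)cc1)C[C@H]2O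
F5 | step 6 | 5-hydroxy-8-iodo-6,7-bis(methoxymethoxy)-4H-chromen-4-one | COCOc1c(I)c2occc(=O)c2c(O)c1OCOC
F6 | step 9 | 6,7-bis(tert-butyldimethylsilyloxy)-5-hydroxy-4H-chromen-4-one | CC(C)(C)[Si](C)(C)Oc1cc2occc(=O)c2c(O)c1O[Si](C)(C)C(C)(C)C
F7 | step 9 | 6,7-bis(tert-butyldimethylsilyloxy)-5-[(3-methylbut-2-en-1-yl)oxy]-4H-chromen-4-one | CC(C)=CCOc1c(O[Si](C)(C)C(C)(C)C)c(O[Si](C)(C)C(C)(C)C)cc2occc(=O)c12
F8 | step 9 | 6,7-bis(tert-butyldimethylsilyloxy)-5-hydroxy-8-(3-methylbut-2-en-1-yl)-4H-chromen-4-one | CC(C)=CCc1c(O[Si](C)(C)C(C)(C)C)c(O[Si](C)(C)C(C)(C)C)c(O)c2c1occc2=O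
F9 | step 9 | 5,6,7-tris(tert-butyldimethylsilyloxy)-8-(3-methylbut-2-en-1-yl)-4H-chromen-4-one | CC(C)=CCc1c(O[Si](C)(C)C(C)(C)C)c(O[Si](C)(C)C(C)(C)C)c(O[Si](C)(C)C(C)(C)C)c2c1occc2=O
F10 | step 9 | (2S)-5,6,7-tris(tert-butyldimethylsilyloxy)-2-[4-(tert-butyldimethylsilyloxy)phenyl]-8-(3-methylbut-2-en-1-yl)-2,3-dihydro-4H-chromen-4-one | CC(C)=CCc1c(O[Si](C)(C)C(C)(C)C)c(O[Si](C)(C)C(C)(C)C)c(O[Si](C)(C)C(C)(C)C)c2c1O[C@H](c1ccc(O[Si](C)(C)C(C)(C)C)cc1)CC2=O
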